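**Plan**
- Numbering: butenolide O1, C2(=O), C3(CH3), C4(O-acyl), C5; chain C6(=CH) to C18, with C7 the stereocentre and the furan on C18.
- Retrosynthetic cuts, in order: the O-acyl ester; C3–C4 (Dieckmann) and O1–C5 (copper C–O coupling) of the butenolide; C4–C5 and C5–C6 back to the C6 aldehyde; C18–furan; then C14–C15 with C15–CH3, and C10–C11 with C11–CH3.
- Enabling feature: C11=C12 and C15=C16 are both E, methyl-bearing trisubstituted alkenes, each followed by two CH2 groups (C13–C14 and C17–C18). That is exactly what remains of a 2,3-dihydrofuran ring substituted at C5 once its vinylic C5–O bond is broken, so each unit comes from one temporary dihydrofuran ring.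
- Forward: (S)-β-citronellene gives the C6–C10 iodide; two lithio-dihydrofuran/cuprate/iodomethane cycles extend the chain to C14 and then C18; the purchased furan ring is attached at C18; the butenolide ring is closed in the penultimate step and O-acylated last.
- Stereochemistry: C7 comes from (S)-β-citronellene; the two chain E alkenes from the ring-locked 1,2-metallate shift and retentive methylation; the exocyclic E alkene from syn hydrostannation, carried with retention through iodination, C–O coupling and ring closure.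

Key step: step 9

Assumption: the SMILES is read as 7S with an E exocyclic C5=C6 alkene (chain cis to C4, trans to O1); 10 is made fresh by step 8 for each of steps 9 and 11.

**Route**

Step 1
Reactants: 1 (S)-β-citronellene [(3S)-3,7-dimethylocta-1,6-diene]
Product: 2 2,2-dimethyl-3-[(3S)-3-methylpent-4-en-1-yl]oxirane (both epimers at the oxirane carbon)
Conditions: mCPBA (1.0 equiv), NaHCO3, CH2Cl2, 0 °C
Reagents that add atoms: mCPBA, OOC(=O)c1cccc(Cl)c1
Why: Prilezhaev epoxidation is chemoselective for the electron-rich trisubstituted alkene over the terminal vinyl group, and the uncontrolled new oxirane centre is of no consequence because it is destroyed in step 2.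

Step 2
Reactants: 2 2,2-dimethyl-3-[(3S)-3-methylpent-4-en-1-yl]oxirane
Product: 3 (4S)-4-methylhex-5-enal
Conditions: H5IO6, THF/H2O, 0 °C to rt
Reagents that add atoms: none
Why: Periodic acid opens the epoxide to the glycol and cleaves it in the same flask (Malaprade glycol cleavage), so acetone is lost, the aldehyde keeps the former epoxide oxygen, and the vinyl group and the stereocentre are untouched.

Step 3
Reactants: 3 (4S)-4-methylhex-5-enal
Product: 4 (4S)-4-methylhex-5-en-1-ol
Conditions: NaBH4, MeOH, 0 °C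
Reagents that add atoms: none
Why: Hydride reduction of the aldehyde with NaBH4 is fast and leaves the isolated vinyl group and the remote stereocentre alone.

Step 4
Reactants: 4 (4S)-4-methylhex-5-en-1-ol
Product: 5 (3S)-6-bromo-3-methylhex-1-ene
Conditions: CBr4, PPh3, CH2Cl2, 0 °C
Reagents that add atoms: carbon tetrabromide, BrC(Br)(Br)Br
Why: The Appel reaction converts the primary alcohol into a bromide under neutral conditions, giving a handle that is inert to ozone and to silylation and is later exchanged for iodide.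

Step 5
Reactants: 5 (3S)-6-bromo-3-methylhex-1-ene
Product: 6 (2S)-5-bromo-2-methylpentan-1-ol
Conditions: O3, CH2Cl2/MeOH, −78 °C; then NaBH4, −78 to 0 °C
Reagents that add atoms: ozone, [O-][O+]=O
Why: Ozonolysis of the only alkene with reductive NaBH4 work-up turns the vinyl group into the CH2OH that becomes C6, and because no bond to the stereocentre is broken and the transient aldehyde is reduced cold, the configuration that becomes C7 is kept.

Step 6
Reactants: 6 (2S)-5-bromo-2-methylpentan-1-ol
Product: 7 {[(2S)-5-bromo-2-methylpentyl]oxy}(tert-butyl)dimethylsilane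
Conditions: TBSCl, imidazole, CH2Cl2, 0 °C to rt
Reagents that add atoms: TBSCl, CC(C)(C)[Si](C)(C)Cl
Why: Silylation of the primary alcohol with TBSCl and imidazole gives an ether that tolerates organolithium and organocopper reagents and the later iodinations.

Step 7
Reactants: 7 {[(2S)-5-bromo-2-methylpentyl]oxy}(tert-butyl)dimethylsilane
Product: 8 tert-butyl{[(2S)-5-iodo-2-methylpentyl]oxy}dimethylsilane
Conditions: NaI, acetone, reflux
Reagents that add atoms: NaI, [Na+].[I-]
Why: Finkelstein exchange (SN2 at the primary carbon) is driven by precipitation of NaBr from acetone and supplies the iodide needed for clean iodine–lithium exchange.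

Step 8
Reactants: 9 2,3-dihydrofuran
Product: 10 5-lithio-2,3-dihydrofuran (4,5-dihydrofuran-2-yllithium), used at once as a solution
Conditions: t-BuLi, THF/pentane, −78 to 0 °C
Reagents that add atoms: t-BuLi, [Li]C(C)(C)C
Why: Vinylic deprotonation of the cyclic enol ether at the carbon next to oxygen by t-BuLi is the standard entry to this α-alkoxyalkenyllithium.

Step 9
Reactants: 8 tert-butyl{[(2S)-5-iodo-2-methylpentyl]oxy}dimethylsilane; 10 5-lithio-2,3-dihydrofuran; 11 iodomethane
Product: 16 (3E,8S)-9-[(tert-butyldimethylsilyl)oxy]-4,8-dimethylnon-3-en-1-ol, via alkyllithium 12 (not isolated), via alkylcopper 13 (not isolated), via mixed cuprate 14 (not isolated), via alkenylcopper alkoxide 15 (not isolated)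
Conditions: t-BuLi (2.1 equiv), Et2O/pentane, −78 °C; CuBr·SMe2, Me2S/Et2O, −78 to −45 °C; 10 in THF, −78 °C to rt; MeI, DMPU, 0 °C to rt
Reagents that add atoms: iodomethane 11, CI
Why: Iodine–lithium exchange gives alkyllithium 12, CuBr·SMe2 turns it into alkylcopper 13, and 10 adds to give the mixed lithium cuprate 14, in which copper carries the chiral alkyl group and C5 of the dihydrofuran. On warming, the alkyl group migrates from copper to that carbon (1,2-metallate shift) with inversion, entering opposite the ring C–O bond as it breaks; this forms C10–C11, opens the five-membered ring and leaves alkenylcopper 15 with the new chain trans to the CH2CH2OLi arm. Iodomethane then alkylates the alkenyl–copper bond with retention (C11–CH3), so only the E alkene can result. The closest known reaction type is the 1,2-metallate rearrangement of α-alkoxyalkenyl cuprates with electrophilic trapping, used for E-trisubstituted isoprenoid alkenes. No ring is closed and no stereocentre is made; C7 is remote and unaffected. The step needs E geometry, secured by the ring that holds O and C13 cis before the shift, and full use of the chiral alkyl group, secured by the 1:1:1 stoichiometry in which that alkyl group is the only ligand able to migrate.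

Step 10
Reactants: 16 (3E,8S)-9-[(tert-butyldimethylsilyl)oxy]-4,8-dimethylnon-3-en-1-ol
Product: 17 tert-butyl{[(2S,6E)-9-iodo-2,6-dimethylnon-6-en-1-yl]oxy}dimethylsilane
Conditions: I2, PPh3, imidazole, CH2Cl2, 0 °C
Reagents that add atoms: iodine, II
Why: Appel-type iodination converts the primary homoallylic alcohol into the iodide under buffered conditions that leave the silyl ether and the alkene geometry intact.

Step 11
Reactants: 17 tert-butyl{[(2S,6E)-9-iodo-2,6-dimethylnon-6-en-1-yl]oxy}dimethylsilane; 10 5-lithio-2,3-dihydrofuran; 11 iodomethane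
Product: 22 (3E,7E,12S)-13-[(tert-butyldimethylsilyl)oxy]-4,8,12-trimethyltrideca-3,7-dien-1-ol, via alkyllithium 18 (not isolated), via alkylcopper 19 (not isolated), via mixed cuprate 20 (not isolated), via alkenylcopper alkoxide 21 (not isolated)
Conditions: t-BuLi (2.1 equiv), Et2O/pentane, −78 °C; CuBr·SMe2, Me2S/Et2O, −78 to −45 °C; 10 in THF, −78 °C to rt; MeI, DMPU, 0 °C to rt
Reagents that add atoms: iodomethane 11, CI
Why: The same sequence as in step 9 (iodine–lithium exchange, cuprate formation, 1,2-metallate shift with ring opening, retentive methylation) forms C14–C15 and C15–CH3 and fixes the second E alkene by the same ring-locked geometry.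

Step 12
Reactants: 22 (3E,7E,12S)-13-[(tert-butyldimethylsilyl)oxy]-4,8,12-trimethyltrideca-3,7-dien-1-ol
Product: 23 tert-butyl{[(2S,6E,10E)-13-iodo-2,6,10-trimethyltrideca-6,10-dien-1-yl]oxy}dimethylsilane
Conditions: I2, PPh3, imidazole, CH2Cl2, 0 °C
Reagents that add atoms: iodine, II
Why: Appel-type iodination of the primary homoallylic alcohol, as in step 10, gives the electrophile for attaching the furan.

Step 13
Reactants: 23 tert-butyl{[(2S,6E,10E)-13-iodo-2,6,10-trimethyltrideca-6,10-dien-1-yl]oxy}dimethylsilane; 24 3-bromofuran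
Product: 26 tert-butyl{[(2S,6E,10E)-13-(furan-3-yl)-2,6,10-trimethyltrideca-6,10-dien-1-yl]oxy}dimethylsilane, via 3-furyllithium 25 (not isolated)
Conditions: 24, n-BuLi, THF, −78 °C; then 23, DMPU, −78 to −45 °C
Reagents that add atoms: none
Why: Bromine–lithium exchange at −78 °C gives 3-furyllithium, which is kept below the temperature at which it isomerises to the 2-lithio isomer and displaces the primary iodide (SN2) in the presence of DMPU to form the C18–furan bond.

Step 14
Reactants: 26 tert-butyl{[(2S,6E,10E)-13-(furan-3-yl)-2,6,10-trimethyltrideca-6,10-dien-1-yl]oxy}dimethylsilane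
Product: 27 (2S,6E,10E)-13-(furan-3-yl)-2,6,10-trimethyltrideca-6,10-dien-1-ol
Conditions: Bu4NF, THF, rt
Reagents that add atoms: none
Why: Fluoride-mediated desilylation frees the primary alcohol without touching the furan or the alkenes.

Step 15
Reactants: 27 (2S,6E,10E)-13-(furan-3-yl)-2,6,10-trimethyltrideca-6,10-dien-1-ol
Product: 28 (2S,6E,10E)-13-(furan-3-yl)-2,6,10-trimethyltrideca-6,10-dienal
Conditions: Dess–Martin periodinane, NaHCO3, CH2Cl2, 0 °C to rt
Reagents that add atoms: none
Why: Dess–Martin oxidation under bicarbonate buffer gives the aldehyde under neutral conditions that should neither epimerise the α-stereocentre C7 nor attack the furan.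

Step 16
Reactants: 28 (2S,6E,10E)-13-(furan-3-yl)-2,6,10-trimethyltrideca-6,10-dienal
Product: 29 3-[(3E,7E,12S)-14,14-dibromo-4,8,12-trimethyltetradeca-3,7,13-trien-1-yl]furan
Conditions: CBr4, PPh3, Et3N, CH2Cl2, 0 °C
Reagents that add atoms: carbon tetrabromide, BrC(Br)(Br)Br
Why: Ramirez dibromoolefination (first stage of the Corey–Fuchs sequence) adds C5 to the aldehyde carbon C6 under buffered, non-basic conditions that spare the α-stereocentre.

Step 17
Reactants: 29 3-[(3E,7E,12S)-14,14-dibromo-4,8,12-trimethyltetradeca-3,7,13-trien-1-yl]furan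
Product: 31 methyl (4S,8E,12E)-15-(furan-3-yl)-4,8,12-trimethylpentadeca-8,12-dien-2-ynoate, via lithium acetylide 30 (not isolated)
Conditions: n-BuLi (2.05 equiv), THF, −78 °C; then ClCO2Me, −78 to 0 °C
Reagents that add atoms: methyl chloroformate, COC(Cl)=O
Why: Bromine–lithium exchange and Fritsch–Buttenberg–Wiechell rearrangement (second stage of the Corey–Fuchs sequence) give the lithium acetylide, which is acylated in the same flask by methyl chloroformate to add C4 as the ester carbon.

Step 18
Reactants: 31 methyl (4S,8E,12E)-15-(furan-3-yl)-4,8,12-trimethylpentadeca-8,12-dien-2-ynoate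
Product: 32 methyl (2E,4S,8E,12E)-15-(furan-3-yl)-4,8,12-trimethyl-2-(tributylstannyl)pentadeca-2,8,12-trienoate
Conditions: Bu3SnH, Pd(PPh3)4 (cat.), THF, 0 °C to rt
Reagents that add atoms: tributyltin hydride, CCCC[SnH](CCCC)CCCC
Why: Hydrostannation of an alkynoate catalysed by zerovalent palladium is a syn addition that places tin on the α-carbon (C5) and hydrogen on C6, so the chain ends up cis to the ester group, which is the geometry needed for the E exocyclic alkene.

Step 19
Reactants: 32 methyl (2E,4S,8E,12E)-15-(furan-3-yl)-4,8,12-trimethyl-2-(tributylstannyl)pentadeca-2,8,12-trienoate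
Product: 33 methyl (2E,4S,8E,12E)-15-(furan-3-yl)-2-iodo-4,8,12-trimethylpentadeca-2,8,12-trienoate
Conditions: I2 (1.05 equiv), CH2Cl2, −78 to 0 °C
Reagents that add atoms: iodine, II
Why: Iododestannylation is an ipso electrophilic substitution with retention of alkene geometry and is much faster than any reaction of iodine with the trisubstituted alkenes or the furan at low temperature.

Step 20
Reactants: 33 methyl (2E,4S,8E,12E)-15-(furan-3-yl)-2-iodo-4,8,12-trimethylpentadeca-2,8,12-trienoate
Product: 34 methyl (2E,4S,8E,12E)-15-(furan-3-yl)-4,8,12-trimethyl-2-(propanoyloxy)pentadeca-2,8,12-trienoate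
Conditions: EtCO2Na, CuI, NMP, 70 °C, dark
Reagents that add atoms: sodium propanoate, CCC(=O)[O-].[Na+]
Why: Ullmann-type C–O coupling of an alkenyl iodide with a copper carboxylate (formed from CuI and sodium propanoate, monovalent copper throughout) replaces iodine by the propanoyloxy group with retention of geometry and forms the future O1–C5 bond.

Step 21
Reactants: 34 methyl (2E,4S,8E,12E)-15-(furan-3-yl)-4,8,12-trimethyl-2-(propanoyloxy)pentadeca-2,8,12-trienoate
Product: 35 (5E)-5-[(2S,6E,10E)-13-(furan-3-yl)-2,6,10-trimethyltrideca-6,10-dien-1-ylidene]-4-hydroxy-3-methylfuran-2(5H)-one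
Conditions: LiN(SiMe3)2 (2.2 equiv), THF, −78 to 0 °C; then cold 0.5 M HCl
Reagents that add atoms: none
Why: In this Dieckmann condensation the kinetically formed propanoate enolate attacks the neighbouring methyl ester (5-exo-trig) to close the butenolide ring as the stable tetronate anion; the C5=C6 bond is not involved, so its E geometry is carried over, and the low temperature and hindered base disfavour deprotonation at C7.

Step 22
Reactants: 36 15-methylhexadecanoic acid
Product: 37 15-methylhexadecanoyl chloride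
Conditions: (COCl)2, DMF (cat.), CH2Cl2, 0 °C to rt
Reagents that add atoms: oxalyl chloride, ClC(=O)C(Cl)=O
Why: Conversion of the acid into its chloride with oxalyl chloride under DMF catalysis (Vilsmeier-type activation) gives the acylating agent with only gaseous by-products.

Step 23
Reactants: 35 (5E)-5-[(2S,6E,10E)-13-(furan-3-yl)-2,6,10-trimethyltrideca-6,10-dien-1-ylidene]-4-hydroxy-3-methylfuran-2(5H)-one; 37 15-methylhexadecanoyl chloride
Product: 38 (2E)-2-[(2S,6E,10E)-13-(furan-3-yl)-2,6,10-trimethyltrideca-6,10-dien-1-ylidene]-4-methyl-5-oxo-2,5-dihydrofuran-3-yl 15-methylhexadecanoate (CNP0210898.1)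
Conditions: Et3N, CH2Cl2, 0 °C
Reagents that add atoms: none
Why: O-acylation of the tetronic acid at its C4 oxygen by the acid chloride with Et3N is the only course open because C3 already carries a methyl group, and the mild conditions keep the E exocyclic alkene and C7 intact.

**Compound list**

1 | (S)-β-citronellene, (3S)-3,7-dimethylocta-1,6-diene | C=C[C@@H](C)CCC=C(C)C | starting material
2 | 2,2-dimethyl-3-[(3S)-3-methylpent-4-en-1-yl]oxirane (epimers at the oxirane carbon) | C=C[C@@H](C)CCC1OC1(C)C | intermediate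
3 | (4S)-4-methylhex-5-enal | C=C[C@@H](C)CCC=O | intermediate
4 | (4S)-4-methylhex-5-en-1-ol | C=C[C@@H](C)CCCO | intermediate
5 | (3S)-6-bromo-3-methylhex-1-ene | C=C[C@@H](C)CCCBr | intermediate
6 | (2S)-5-bromo-2-methylpentan-1-ol | OC[C@@H](C)CCCBr | intermediate
7 | {[(2S)-5-bromo-2-methylpentyl]oxy}(tert-butyl)dimethylsilane | CC(C)(C)[Si](C)(C)OC[C@@H](C)CCCBr | intermediate
8 | tert-butyl{[(2S)-5-iodo-2-methylpentyl]oxy}dimethylsilane | CC(C)(C)[Si](C)(C)OC[C@@H](C)CCCI | intermediate
9 | 2,3-dihydrofuran | C1CC=CO1 | starting material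
10 | 5-lithio-2,3-dihydrofuran | [Li]C1=CCCO1 | intermediate
11 | iodomethane | CI | starting material
12 | {(4S)-5-[(tert-butyldimethylsilyl)oxy]-4-methylpentyl}lithium | CC(C)(C)[Si](C)(C)OC[C@@H](C)CCC[Li] | intermediate
13 | {(4S)-5-[(tert-butyldimethylsilyl)oxy]-4-methylpentyl}copper | CC(C)(C)[Si](C)(C)OC[C@@H](C)CCC[Cu] | intermediate
14 | lithium {(4S)-5-[(tert-butyldimethylsilyl)oxy]-4-methylpentyl}(4,5-dihydrofuran-2-yl)cuprate | [Li+].CC(C)(C)[Si](C)(C)OC[C@@H](C)CCC[Cu-]C1=CCCO1 | intermediate
15 | lithium (3Z,8S)-9-[(tert-butyldimethylsilyl)oxy]-4-cuprio-8-methylnon-3-en-1-olate (copper cis to the CH2CH2OLi arm) | CC(C)(C)[Si](C)(C)OC[C@@H](C)CCC/C([Cu])=C/CCO[Li] | intermediate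
16 | (3E,8S)-9-[(tert-butyldimethylsilyl)oxy]-4,8-dimethylnon-3-en-1-ol | CC(C)(C)[Si](C)(C)OC[C@@H](C)CCC/C(C)=C/CCO | intermediate
17 | tert-butyl{[(2S,6E)-9-iodo-2,6-dimethylnon-6-en-1-yl]oxy}dimethylsilane | CC(C)(C)[Si](C)(C)OC[C@@H](C)CCC/C(C)=C/CCI | intermediate
18 | {(3E,8S)-9-[(tert-butyldimethylsilyl)oxy]-4,8-dimethylnon-3-en-1-yl}lithium | CC(C)(C)[Si](C)(C)OC[C@@H](C)CCC/C(C)=C/CC[Li] | intermediate
19 | {(3E,8S)-9-[(tert-butyldimethylsilyl)oxy]-4,8-dimethylnon-3-en-1-yl}copper | CC(C)(C)[Si](C)(C)OC[C@@H](C)CCC/C(C)=C/CC[Cu] | intermediate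
20 | lithium {(3E,8S)-9-[(tert-butyldimethylsilyl)oxy]-4,8-dimethylnon-3-en-1-yl}(4,5-dihydrofuran-2-yl)cuprate | [Li+].CC(C)(C)[Si](C)(C)OC[C@@H](C)CCC/C(C)=C/CC[Cu-]C1=CCCO1 | intermediate
21 | lithium (3Z,7E,12S)-13-[(tert-butyldimethylsilyl)oxy]-4-cuprio-8,12-dimethyltrideca-3,7-dien-1-olate (copper cis to the CH2CH2OLi arm) | CC(C)(C)[Si](C)(C)OC[C@@H](C)CCC/C(C)=C/CC/C([Cu])=C/CCO[Li] | intermediate
22 | (3E,7E,12S)-13-[(tert-butyldimethylsilyl)oxy]-4,8,12-trimethyltrideca-3,7-dien-1-ol | CC(C)(C)[Si](C)(C)OC[C@@H](C)CCC/C(C)=C/CC/C(C)=C/CCO | intermediate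
23 | tert-butyl{[(2S,6E,10E)-13-iodo-2,6,10-trimethyltrideca-6,10-dien-1-yl]oxy}dimethylsilane | CC(C)(C)[Si](C)(C)OC[C@@H](C)CCC/C(C)=C/CC/C(C)=C/CCI | intermediate
24 | 3-bromofuran | Brc1ccoc1 | starting material
25 | 3-furyllithium | [Li]c1ccoc1 | intermediate
26 | tert-butyl{[(2S,6E,10E)-13-(furan-3-yl)-2,6,10-trimethyltrideca-6,10-dien-1-yl]oxy}dimethylsilane | CC(C)(C)[Si](C)(C)OC[C@@H](C)CCC/C(C)=C/CC/C(C)=C/CCc1ccoc1 | intermediate
27 | (2S,6E,10E)-13-(furan-3-yl)-2,6,10-trimethyltrideca-6,10-dien-1-ol | OC[C@@H](C)CCC/C(C)=C/CC/C(C)=C/CCc1ccoc1 | intermediate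
28 | (2S,6E,10E)-13-(furan-3-yl)-2,6,10-trimethyltrideca-6,10-dienal | O=C[C@@H](C)CCC/C(C)=C/CC/C(C)=C/CCc1ccoc1 | intermediate
29 | 3-[(3E,7E,12S)-14,14-dibromo-4,8,12-trimethyltetradeca-3,7,13-trien-1-yl]furan | BrC(Br)=C[C@@H](C)CCC/C(C)=C/CC/C(C)=C/CCc1ccoc1 | intermediate
30 | lithium (3S,7E,11E)-14-(furan-3-yl)-3,7,11-trimethyltetradeca-7,11-dien-1-yn-1-ide | [Li]C#C[C@@H](C)CCC/C(C)=C/CC/C(C)=C/CCc1ccoc1 | intermediate
31 | methyl (4S,8E,12E)-15-(furan-3-yl)-4,8,12-trimethylpentadeca-8,12-dien-2-ynoate | COC(=O)C#C[C@@H](C)CCC/C(C)=C/CC/C(C)=C/CCc1ccoc1 | intermediate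
32 | methyl (2E,4S,8E,12E)-15-(furan-3-yl)-4,8,12-trimethyl-2-(tributylstannyl)pentadeca-2,8,12-trienoate (chain cis to the ester) | COC(=O)/C([Sn](CCCC)(CCCC)CCCC)=C\[C@@H](C)CCC/C(C)=C/CC/C(C)=C/CCc1ccoc1 | intermediate
33 | methyl (2E,4S,8E,12E)-15-(furan-3-yl)-2-iodo-4,8,12-trimethylpentadeca-2,8,12-trienoate | COC(=O)/C(I)=C\[C@@H](C)CCC/C(C)=C/CC/C(C)=C/CCc1ccoc1 | intermediate
34 | methyl (2E,4S,8E,12E)-15-(furan-3-yl)-4,8,12-trimethyl-2-(propanoyloxy)pentadeca-2,8,12-trienoate | COC(=O)/C(OC(=O)CC)=C\[C@@H](C)CCC/C(C)=C/CC/C(C)=C/CCc1ccoc1 | intermediate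
35 | (5E)-5-[(2S,6E,10E)-13-(furan-3-yl)-2,6,10-trimethyltrideca-6,10-dien-1-ylidene]-4-hydroxy-3-methylfuran-2(5H)-one | CC1=C(O)/C(=C\[C@@H](C)CCC/C(C)=C/CC/C(C)=C/CCc2ccoc2)OC1=O | intermediate
36 | 15-methylhexadecanoic acid | OC(=O)CCCCCCCCCCCCCC(C)C | starting material
37 | 15-methylhexadecanoyl chloride | ClC(=O)CCCCCCCCCCCCCC(C)C | intermediate
38 | (2E)-2-[(2S,6E,10E)-13-(furan-3-yl)-2,6,10-trimethyltrideca-6,10-dien-1-ylidene]-4-methyl-5-oxo-2,5-dihydrofuran-3-yl 15-methylhexadecanoate | CC1=C(OC(=O)CCCCCCCCCCCCCC(C)C)/C(=C\[C@@H](C)CCC/C(C)=C/CC/C(C)=C/CCc2ccoc2)OC1=O | target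

**Step count**

Total: 23 steps (step 8 is run twice). Longest linear sequence: 21 steps (1–7, 9–21, 23).

**Steps most likely to fail**

1. Step 20 (copper C–O coupling). The substitution at a hindered, electron-poor alkenyl iodide may be slow, and on heating the alkene may isomerise, the iodine may be lost by reduction, or the enoate may deconjugate through γ-deprotonation. The fallback sets out from aldehyde 28 and returns at enol ester 34, bypassing steps 16 to 20. Commercially available methyl 2-[bis(2,2,2-trifluoroethoxy)phosphoryl]acetate is converted by diazo transfer (4-acetamidobenzenesulfonyl azide, DBU, MeCN) into methyl 2-[bis(2,2,2-trifluoroethoxy)phosphoryl]-2-diazoacetate F1. O–H insertion of F1 into propanoic acid, catalysed by Rh2(OAc)4, gives methyl 2-[bis(2,2,2-trifluoroethoxy)phosphoryl]-2-(propanoyloxy)acetate F2. Still–Gennari olefination of 28 with F2 (KN(SiMe3)2, 18-crown-6, THF, −78 °C) should place the chain cis to the ester under kinetic control and so deliver 34 directly.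

2. Step 9 (cuprate 1,2-metallate shift). The alkylcopper or the cuprate may decay thermally (β-hydride loss, homocoupling) before the shift, or the alkenylcopper may be protonated instead of methylated, leaving a disubstituted alkene. The fallback sets out from 8 and 10 and returns at 16, making the same two bonds on the same temporary ring in two separate steps. Alkylation of 10 with iodide 8 (THF/DMPU, −78 to 0 °C) forms C10–C11 and gives tert-butyl{[(2S)-5-(4,5-dihydrofuran-2-yl)-2-methylpentyl]oxy}dimethylsilane F3. Nickel-catalysed Kumada-type coupling of MeMgBr at the vinylic C–O bond of F3 (NiCl2(PPh3)2 cat., toluene, reflux) then replaces oxygen by methyl with retention and opens the ring to the E homoallylic alcohol 16.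

3. Step 13 (alkylation of 3-furyllithium). The homoallylic iodide may undergo E2 elimination to a 1,3-diene, and 3-furyllithium may isomerise to the 2-lithio isomer before it is alkylated. The fallback sets out from 23 and returns at 26 by reversing the polarity of the coupling. Iodine–lithium exchange of 23 (t-BuLi, Et2O, −78 °C) and capture with B-methoxy-9-BBN gives the lithium B-alkyl-B-methoxy-9-BBN borate F4. B-alkyl Suzuki–Miyaura coupling of F4 with 3-bromofuran 24 (PdCl2(dppf), K3PO4, DMF/THF, rt to 50 °C) then gives 26.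

**Further compounds**

F1 | step 20 | methyl 2-[bis(2,2,2-trifluoroethoxy)phosphoryl]-2-diazoacetate | COC(=O)C(=[N+]=[N-])P(=O)(OCC(F)(F)F)OCC(F)(F)F
F2 | step 20 | methyl 2-[bis(2,2,2-trifluoroethoxy)phosphoryl]-2-(propanoyloxy)acetate (racemic) | CCC(=O)OC(C(=O)OC)P(=O)(OCC(F)(F)F)OCC(F)(F)F
F3 | step 9 | tert-butyl{[(2S)-5-(4,5-dihydrofuran-2-yl)-2-methylpentyl]oxy}dimethylsilane | CC(C)(C)[Si](C)(C)OC[C@@H](C)CCCC1=CCCO1
F4 | step 13 | lithium B-methoxy-B-{(3E,7E,12S)-13-[(tert-butyldimethylsilyl)oxy]-4,8,12-trimethyltrideca-3,7-dien-1-yl}-9-borabicyclo[3.3.1]nonane ate complex | [Li+].CO[B-]1(CC/C=C(C)/CC/C=C(C)/CCC[C@H](C)CO[Si](C)(C)C(C)(C)C)C2CCCC1CCC2
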